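## Retrosynthetic overview

- Numbering (germacrane): C6 carries the lactone O, C7 carries C11(=C13H2)–C12(=O), C8 the isobutyrate, C9 the 2-hydroxyisobutyrate, C10 the CH2OH (C14), C4 the methyl; both ring alkenes (C1=C10, C4=C5) are Z.
- 37 ⇐ 36 (O14 silyl ether) ⇐ 35 by palladium-catalysed cyclocarbonylation: CO becomes C12 and the lactone closes by forming C11–C12. Enabling feature: on the ten-membered ring the free O6–H (on C6) and the ethynyl group C11≡C13 (on the adjacent C7) are trans-vicinal, so O6, C6, C7, C11 and the incoming C12 complete a five-membered ring; the whole α-methylene lactone appears in one operation.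
- 35 ⇐ carbocycle 29 by ring-closing metathesis at C4=C5 of triene 28; the ethynyl group travels as a gem-dibromoalkene (inert to the Grignard reagent and to ruthenium), is unmasked after ring closure, and the esters go on O9, then O8.
- 28 ⇐ aldehyde 25 + alkenyl iodide 7 (C9–C10 bond, chelation control sets C9; C1=C10 geometry from trans-hydrostannation); 25 ⇐ two Evans aldol reactions on one oxazolidinone (C6, then C7 and C8).
- Order of ring formation: ten-membered carbocycle (ring A, step 17), then lactone (ring B, step 23).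

Key step: step 23

Remark: the SMILES is read literally as 1(10)Z,4Z and 6R,7S,8S,9S; compounds 11 and 17 are taken as purchasable.

## Route

Step 1
Reactants: 1 prop-2-yn-1-ol; 2 4-bromo-2-methylbut-1-ene
Product: 4 6-methylhept-6-en-2-yn-1-ol, via dilithium prop-2-yn-1-olate 3 (not isolated)
Conditions: LiNH2 (2.2 equiv), NH3(l)/THF, −33 °C; then 2; H2O work-up
Reagents that add atoms: none
Why: C-alkylation of the propargyl alcohol dianion (acetylide SN2 on a primary bromide) should work because the acetylide carbon is far more nucleophilic than the alkoxide.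

Step 2
Reactants: 4 6-methylhept-6-en-2-yn-1-ol
Product: 5 (Z)-6-methyl-2-(tributylstannyl)hepta-2,6-dien-1-ol
Conditions: Bu3SnH (1.1 equiv), [Cp*RuCl]4 (1 mol%), CH2Cl2, rt
Reagents that add atoms: tributyltin hydride, CCCC[SnH](CCCC)CCCC
Why: Hydroxyl-directed ruthenium-catalysed trans-hydrostannation should place tin on the alkyne carbon next to the CH2OH group (future C10) and deliver hydrogen anti, so the C2 chain ends up cis to tin, which is the C1=C10 geometry of the target.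

Step 3
Reactants: 5 (Z)-6-methyl-2-(tributylstannyl)hepta-2,6-dien-1-ol
Product: 6 (Z)-2-iodo-6-methylhepta-2,6-dien-1-ol
Conditions: I2 (1.05 equiv), CH2Cl2, 0 °C
Reagents that add atoms: iodine, [I][I]
Why: Iododestannylation of an alkenylstannane proceeds with retention of the alkene geometry.

Step 4
Reactants: 6 (Z)-2-iodo-6-methylhepta-2,6-dien-1-ol
Product: 7 tert-butyl{[(Z)-2-iodo-6-methylhepta-2,6-dien-1-yl]oxy}diphenylsilane
Conditions: t-BuPh2SiCl, imidazole, CH2Cl2, rt
Reagents that add atoms: tert-butyl(chloro)diphenylsilane, CC(C)(C)[Si](Cl)(c1ccccc1)c1ccccc1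
Why: Standard silylation of a primary allylic alcohol gives an ether that should survive every step up to the last one.

Step 5
Reactants: 8 2-hydroxy-2-methylpropanoic acid
Product: 10 2-methyl-2-(triethylsilyloxy)propanoic acid, via triethylsilyl ester 9 (not isolated)
Conditions: Et3SiCl (2.2 equiv), imidazole, DMF, rt; then MeOH/H2O, rt
Reagents that add atoms: chlorotriethylsilane, CC[Si](Cl)(CC)CC
Why: Bis-silylation followed by hydrolysis of the very labile silyl ester should leave the tertiary silyl ether and free the acid.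

Step 6
Reactants: 11 (S)-4-benzyl-3-(2-chloroacetyl)oxazolidin-2-one; 12 acrolein
Product: 14 (S)-4-benzyl-3-[(2S,3R)-2-chloro-3-hydroxypent-4-enoyl]oxazolidin-2-one, via dibutylboron enolate 13 (not isolated)
Conditions: Bu2BOTf, i-Pr2NEt, CH2Cl2, −78 to 0 °C; then 12, −78 °C; H2O2, MeOH, pH 7 buffer
Reagents that add atoms: none
Why: Evans syn aldol reaction of a haloacetyl imide: the Z-boron enolate should add through a Zimmerman–Traxler chair on the face away from the benzyl group, which sets the carbinol that becomes C6.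

Step 7
Reactants: 14 (S)-4-benzyl-3-[(2S,3R)-2-chloro-3-hydroxypent-4-enoyl]oxazolidin-2-one
Product: 15 (S)-4-benzyl-3-[(S)-3-hydroxypent-4-enoyl]oxazolidin-2-one
Conditions: Bu3SnH, AIBN (cat.), toluene, 80 °C
Reagents that add atoms: none
Why: Radical dehalogenation (tin hydride chain) should remove the α-chlorine without touching the carbinol or the vinyl group, leaving an acetate-aldol product of defined C6 configuration.

Step 8
Reactants: 15 (S)-4-benzyl-3-[(S)-3-hydroxypent-4-enoyl]oxazolidin-2-one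
Product: 16 (S)-4-benzyl-3-[(S)-3-(triethylsilyloxy)pent-4-enoyl]oxazolidin-2-one
Conditions: Et3SiCl, imidazole, DMF, 0 °C to rt
Reagents that add atoms: chlorotriethylsilane, CC[Si](Cl)(CC)CC
Why: Silylation protects O6 as an ether that is removed later under mild acidic fluoride conditions.

Step 9
Reactants: 16 (S)-4-benzyl-3-[(S)-3-(triethylsilyloxy)pent-4-enoyl]oxazolidin-2-one; 17 2-[(4-methoxybenzyl)oxy]acetaldehyde
Product: 19 (S)-4-benzyl-3-[(2R,3R)-2-{(S)-1-hydroxy-2-[(4-methoxybenzyl)oxy]ethyl}-3-(triethylsilyloxy)pent-4-enoyl]oxazolidin-2-one, via dibutylboron enolate 18 (not isolated)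
Conditions: Bu2BOTf, i-Pr2NEt, CH2Cl2, −78 to 0 °C; then 17, −78 to 0 °C; H2O2, MeOH, pH 7 buffer
Reagents that add atoms: none
Why: Second Evans syn aldol reaction: the auxiliary-controlled Z-boron enolate should set C7 and C8 together (syn aldol relationship, face opposite the benzyl group) independently of the resident C6 centre.

Step 10
Reactants: 19 (S)-4-benzyl-3-[(2R,3R)-2-{(S)-1-hydroxy-2-[(4-methoxybenzyl)oxy]ethyl}-3-(triethylsilyloxy)pent-4-enoyl]oxazolidin-2-one
Product: 20 (2S,3R,4R)-3-(hydroxymethyl)-1-[(4-methoxybenzyl)oxy]-4-(triethylsilyloxy)hex-5-en-2-ol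
Conditions: LiBH4, MeOH (1 equiv), THF, 0 °C
Reagents that add atoms: none
Why: Reductive cleavage of the imide, assisted by the free β-hydroxyl, should turn the acyl carbon (future C11) into a primary alcohol and release the auxiliary.

Step 11
Reactants: 20 (2S,3R,4R)-3-(hydroxymethyl)-1-[(4-methoxybenzyl)oxy]-4-(triethylsilyloxy)hex-5-en-2-ol
Product: 21 (2R,3R)-2-[(4S)-2-(4-methoxyphenyl)-1,3-dioxolan-4-yl]-3-(triethylsilyloxy)pent-4-en-1-ol (both acetal epimers)
Conditions: DDQ (1.2 equiv), 4 Å molecular sieves, CH2Cl2, 0 °C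
Reagents that add atoms: none
Why: Oxidative acetalisation: DDQ turns the benzyl ether into an oxocarbenium ion that the neighbouring O8–H should trap as the five-membered acetal, whereas the primary hydroxyl would need a seven-membered ring.

Step 12
Reactants: 21 (2R,3R)-2-[(4S)-2-(4-methoxyphenyl)-1,3-dioxolan-4-yl]-3-(triethylsilyloxy)pent-4-en-1-ol
Product: 22 (2R,3R)-2-[(4S)-2-(4-methoxyphenyl)-1,3-dioxolan-4-yl]-3-(triethylsilyloxy)pent-4-enal
Conditions: Dess–Martin periodinane, NaHCO3, CH2Cl2, 0 °C to rt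
Reagents that add atoms: none
Why: Buffered Dess–Martin oxidation should give the aldehyde without epimerising C7 or eliminating the β-oxygen groups.

Step 13
Reactants: 22 (2R,3R)-2-[(4S)-2-(4-methoxyphenyl)-1,3-dioxolan-4-yl]-3-(triethylsilyloxy)pent-4-enal
Product: 23 {[(3R,4R)-6,6-dibromo-4-[(4S)-2-(4-methoxyphenyl)-1,3-dioxolan-4-yl]hexa-1,5-dien-3-yl]oxy}triethylsilane
Conditions: CBr4, PPh3, Zn, CH2Cl2, rt (ylide preformed); then 22, pyridine, 0 °C
Reagents that add atoms: carbon tetrabromide, BrC(Br)(Br)Br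
Why: First stage of the Corey–Fuchs reaction (Wittig-type dibromo-olefination) under neutral conditions; the gem-dibromoalkene is a masked alkyne that tolerates Grignard reagents and ruthenium alkylidenes.

Step 14
Reactants: 23 {[(3R,4R)-6,6-dibromo-4-[(4S)-2-(4-methoxyphenyl)-1,3-dioxolan-4-yl]hexa-1,5-dien-3-yl]oxy}triethylsilane
Product: 24 (2S,3R,4R)-3-(2,2-dibromovinyl)-2-[(4-methoxybenzyl)oxy]-4-(triethylsilyloxy)hex-5-en-1-ol
Conditions: i-Bu2AlH (3 equiv), CH2Cl2, −78 to 0 °C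
Reagents that add atoms: none
Why: Regioselective reductive opening of the benzylidene-type acetal: aluminium should bind the less hindered O9 and hydride delivery leaves the 4-methoxybenzyl group on O8, where it is needed for chelation.

Step 15
Reactants: 24 (2S,3R,4R)-3-(2,2-dibromovinyl)-2-[(4-methoxybenzyl)oxy]-4-(triethylsilyloxy)hex-5-en-1-ol
Product: 25 (2S,3R,4R)-3-(2,2-dibromovinyl)-2-[(4-methoxybenzyl)oxy]-4-(triethylsilyloxy)hex-5-enal
Conditions: Dess–Martin periodinane, NaHCO3, CH2Cl2, 0 °C to rt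
Reagents that add atoms: none
Why: Mild oxidation of the primary alcohol gives the α-alkoxy aldehyde (C9) for immediate use.

Step 16
Reactants: 7 tert-butyl{[(Z)-2-iodo-6-methylhepta-2,6-dien-1-yl]oxy}diphenylsilane; 25 (2S,3R,4R)-3-(2,2-dibromovinyl)-2-[(4-methoxybenzyl)oxy]-4-(triethylsilyloxy)hex-5-enal
Product: 28 (3R,4R,5S,6S,7Z)-7-{[(tert-butyldiphenylsilyl)oxy]methyl}-4-(2,2-dibromovinyl)-5-[(4-methoxybenzyl)oxy]-11-methyl-3-(triethylsilyloxy)dodeca-1,7,11-trien-6-ol, via alkenyllithium 26 (not isolated), via alkenylmagnesium bromide 27 (not isolated)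
Conditions: 7, t-BuLi (2 equiv), Et2O, −78 °C; MgBr2·OEt2, −78 to −40 °C; then 25, CH2Cl2, −78 °C
Reagents that add atoms: none
Why: Chelation-controlled (Cram chelate) 1,2-addition: magnesium should bridge the aldehyde oxygen and the α-benzyloxy oxygen so that the alkenyl group attacks anti to the C7 substituent and gives the 8,9-syn relationship (C9), while iodine–lithium exchange and transmetalation keep the alkene geometry.

Step 17
Reactants: 28 (3R,4R,5S,6S,7Z)-7-{[(tert-butyldiphenylsilyl)oxy]methyl}-4-(2,2-dibromovinyl)-5-[(4-methoxybenzyl)oxy]-11-methyl-3-(triethylsilyloxy)dodeca-1,7,11-trien-6-ol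
Product: 29 (1S,2Z,6Z,8R,9R,10S)-2-{[(tert-butyldiphenylsilyl)oxy]methyl}-9-(2,2-dibromovinyl)-10-[(4-methoxybenzyl)oxy]-6-methyl-8-(triethylsilyloxy)cyclodeca-2,6-dien-1-ol
Conditions: second-generation Grubbs catalyst RuCl2(H2IMes)(PCy3)(=CHPh) (10 mol%), toluene (1 mM), 80 °C, argon sparge
Reagents that add atoms: none
Why: Ring-closing metathesis of the C5 vinyl group with the 1,1-disubstituted C4 alkene should close the ten-membered ring with loss of ethylene; the cis C1=C10 alkene pre-folds the chain and the medium ring is expected to favour the Z trisubstituted C4=C5 alkene.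

Step 18
Reactants: 29 (1S,2Z,6Z,8R,9R,10S)-2-{[(tert-butyldiphenylsilyl)oxy]methyl}-9-(2,2-dibromovinyl)-10-[(4-methoxybenzyl)oxy]-6-methyl-8-(triethylsilyloxy)cyclodeca-2,6-dien-1-ol
Product: 30 (1S,2Z,6Z,8R,9R,10S)-2-{[(tert-butyldiphenylsilyl)oxy]methyl}-9-ethynyl-10-[(4-methoxybenzyl)oxy]-6-methyl-8-(triethylsilyloxy)cyclodeca-2,6-dien-1-ol
Conditions: n-BuLi (3.3 equiv), THF, −78 °C; then H2O
Reagents that add atoms: none
Why: Second stage of the Corey–Fuchs reaction: bromine–lithium exchange and Fritsch–Buttenberg–Wiechell rearrangement should give the lithium acetylide, which is protonated on work-up, before any ester is present.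

Step 19
Reactants: 30 (1S,2Z,6Z,8R,9R,10S)-2-{[(tert-butyldiphenylsilyl)oxy]methyl}-9-ethynyl-10-[(4-methoxybenzyl)oxy]-6-methyl-8-(triethylsilyloxy)cyclodeca-2,6-dien-1-ol; 10 2-methyl-2-(triethylsilyloxy)propanoic acid
Product: 32 (1S,2Z,6Z,8R,9R,10S)-2-{[(tert-butyldiphenylsilyl)oxy]methyl}-9-ethynyl-10-[(4-methoxybenzyl)oxy]-6-methyl-8-(triethylsilyloxy)cyclodeca-2,6-dien-1-yl 2-methyl-2-(triethylsilyloxy)propanoate, via mixed anhydride 31 (not isolated)
Conditions: 10, 2,4,6-trichlorobenzoyl chloride, Et3N, THF, rt; then 30, DMAP, toluene, 40 °C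
Reagents that add atoms: none
Why: Yamaguchi esterification is suited to joining a hindered acid with the hindered secondary O9–H, the only free hydroxyl.

Step 20
Reactants: 32 (1S,2Z,6Z,8R,9R,10S)-2-{[(tert-butyldiphenylsilyl)oxy]methyl}-9-ethynyl-10-[(4-methoxybenzyl)oxy]-6-methyl-8-(triethylsilyloxy)cyclodeca-2,6-dien-1-yl 2-methyl-2-(triethylsilyloxy)propanoate
Product: 33 (1S,2Z,6Z,8R,9R,10S)-2-{[(tert-butyldiphenylsilyl)oxy]methyl}-9-ethynyl-10-hydroxy-6-methyl-8-(triethylsilyloxy)cyclodeca-2,6-dien-1-yl 2-methyl-2-(triethylsilyloxy)propanoate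
Conditions: DDQ, CH2Cl2/pH 7 buffer, 0 °C
Reagents that add atoms: none
Why: Oxidative cleavage of the 4-methoxybenzyl ether under buffered conditions should free O8–H only; the hindered O9 ester is not expected to migrate.

Step 21
Reactants: 33 (1S,2Z,6Z,8R,9R,10S)-2-{[(tert-butyldiphenylsilyl)oxy]methyl}-9-ethynyl-10-hydroxy-6-methyl-8-(triethylsilyloxy)cyclodeca-2,6-dien-1-yl 2-methyl-2-(triethylsilyloxy)propanoate
Product: 34 (1S,2Z,6Z,8R,9R,10S)-2-{[(tert-butyldiphenylsilyl)oxy]methyl}-9-ethynyl-6-methyl-10-[(2-methylpropanoyl)oxy]-8-(triethylsilyloxy)cyclodeca-2,6-dien-1-yl 2-methyl-2-(triethylsilyloxy)propanoate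
Conditions: 2-methylpropanoyl chloride, pyridine, DMAP (cat.), CH2Cl2, 0 °C to rt
Reagents that add atoms: 2-methylpropanoyl chloride, CC(C)C(=O)Cl
Why: DMAP-catalysed acylation installs the isobutyrate on O8, the only free hydroxyl.

Step 22
Reactants: 34 (1S,2Z,6Z,8R,9R,10S)-2-{[(tert-butyldiphenylsilyl)oxy]methyl}-9-ethynyl-6-methyl-10-[(2-methylpropanoyl)oxy]-8-(triethylsilyloxy)cyclodeca-2,6-dien-1-yl 2-methyl-2-(triethylsilyloxy)propanoate
Product: 35 (1S,2Z,6Z,8R,9S,10S)-2-{[(tert-butyldiphenylsilyl)oxy]methyl}-9-ethynyl-8-hydroxy-6-methyl-10-[(2-methylpropanoyl)oxy]cyclodeca-2,6-dien-1-yl 2-hydroxy-2-methylpropanoate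
Conditions: HF·pyridine, pyridine, THF, 0 °C
Reagents that add atoms: none
Why: Buffered HF·pyridine should cleave both triethylsilyl ethers much faster than the primary tert-butyldiphenylsilyl ether, and the acidic medium avoids acyl migration to the freed O6–H.

Step 23
Reactants: 35 (1S,2Z,6Z,8R,9S,10S)-2-{[(tert-butyldiphenylsilyl)oxy]methyl}-9-ethynyl-8-hydroxy-6-methyl-10-[(2-methylpropanoyl)oxy]cyclodeca-2,6-dien-1-yl 2-hydroxy-2-methylpropanoate
Product: 36 (3aS,4S,5S,6Z,10Z,11aR)-6-{[(tert-butyldiphenylsilyl)oxy]methyl}-10-methyl-3-methylidene-4-[(2-methylpropanoyl)oxy]-2-oxo-2,3,3a,4,5,8,9,11a-octahydrocyclodeca[b]furan-5-yl 2-hydroxy-2-methylpropanoate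
Conditions: PdCl2(PPh3)2 (5 mol%), SnCl2 (5 mol%), CO (8 atm), MeCN, 75 °C
Reagents that add atoms: carbon monoxide, [C-]#[O+]
Why: Divalent palladium, the free O6–H and CO should form an alkoxycarbonylpalladium species (O6–C(=O)–Pd) whose carbonyl carbon is C12; the ethynyl group on the neighbouring C7 then inserts syn into the Pd–C12 bond, which forms the C11–C12 bond and closes the lactone, and protonolysis of the alkenyl–palladium bond at C13 releases the exo-methylene group and returns divalent palladium. The closest known reaction is the palladium-catalysed cyclocarbonylation of but-3-yn-1-ols and trans-2-ethynylcycloalkanols to α-methylene-γ-butyrolactones, here applied to a ten-membered homopropargylic alcohol. The five-membered ring (O6, C6, C7, C11, C12) closes in a 5-exo-dig acylpalladation, the only mode within reach of the two-atom tether C6–C7. No stereocentre is created: the trans ring fusion is inherited from the 6,7-relationship fixed in steps 6 and 9, and the terminal alkyne guarantees the exocyclic position of the double bond. The step needs site selectivity for O6 and tolerance of allylic C–O bonds: O8 and O9 are acylated, O14 is silylated, the tertiary hydroxyl cannot reach the alkyne, and because palladium stays divalent through the cycle the allylic C9 ester and the allylic C6–O bond of the product should not be ionised. In one operation the step adds the last carbon (C12), makes the C–C and C–O bonds of the lactone and creates the Michael acceptor only at the end of the route.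

Step 24
Reactants: 36 (3aS,4S,5S,6Z,10Z,11aR)-6-{[(tert-butyldiphenylsilyl)oxy]methyl}-10-methyl-3-methylidene-4-[(2-methylpropanoyl)oxy]-2-oxo-2,3,3a,4,5,8,9,11a-octahydrocyclodeca[b]furan-5-yl 2-hydroxy-2-methylpropanoate
Product: 37 (3aS,4S,5S,6Z,10Z,11aR)-6-(hydroxymethyl)-10-methyl-3-methylidene-4-[(2-methylpropanoyl)oxy]-2-oxo-2,3,3a,4,5,8,9,11a-octahydrocyclodeca[b]furan-5-yl 2-hydroxy-2-methylpropanoate (CNP0220567.2)
Conditions: HF·pyridine (excess), THF, 0 °C to rt
Reagents that add atoms: none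
Why: Cleavage of the remaining silyl ether under acidic fluoride conditions should free C14–OH without the basic conditions that would promote acyl migration or conjugate addition to the lactone.

## Compound list

1 | prop-2-yn-1-ol | C#CCO | starting material
2 | 4-bromo-2-methylbut-1-ene | C=C(C)CCBr | starting material
3 | dilithium prop-2-yn-1-olate | [Li]C#CCO[Li] | intermediate
4 | 6-methylhept-6-en-2-yn-1-ol | C=C(C)CCC#CCO | intermediate
5 | (Z)-6-methyl-2-(tributylstannyl)hepta-2,6-dien-1-ol | C=C(C)CC/C=C(\[Sn](CCCC)(CCCC)CCCC)CO | intermediate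
6 | (Z)-2-iodo-6-methylhepta-2,6-dien-1-ol | C=C(C)CC/C=C(\I)CO | intermediate
7 | tert-butyl{[(Z)-2-iodo-6-methylhepta-2,6-dien-1-yl]oxy}diphenylsilane | C=C(C)CC/C=C(\I)CO[Si](c1ccccc1)(c1ccccc1)C(C)(C)C | intermediate
8 | 2-hydroxy-2-methylpropanoic acid | CC(C)(O)C(=O)O | starting material
9 | triethylsilyl 2-methyl-2-(triethylsilyloxy)propanoate | CC[Si](CC)(CC)OC(C)(C)C(=O)O[Si](CC)(CC)CC | intermediate
10 | 2-methyl-2-(triethylsilyloxy)propanoic acid | CC[Si](CC)(CC)OC(C)(C)C(=O)O | intermediate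
11 | (S)-4-benzyl-3-(2-chloroacetyl)oxazolidin-2-one | O=C(CCl)N1[C@@H](Cc2ccccc2)COC1=O | starting material
12 | acrolein (prop-2-enal) | C=CC=O | starting material
13 | dibutylboron (Z)-enolate of 11 | Cl/C=C(\OB(CCCC)CCCC)N1[C@@H](Cc2ccccc2)COC1=O | intermediate
14 | (S)-4-benzyl-3-[(2S,3R)-2-chloro-3-hydroxypent-4-enoyl]oxazolidin-2-one | O=C([C@@H](Cl)[C@H](O)C=C)N1[C@@H](Cc2ccccc2)COC1=O | intermediate
15 | (S)-4-benzyl-3-[(S)-3-hydroxypent-4-enoyl]oxazolidin-2-one | O=C(C[C@H](O)C=C)N1[C@@H](Cc2ccccc2)COC1=O | intermediate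
16 | (S)-4-benzyl-3-[(S)-3-(triethylsilyloxy)pent-4-enoyl]oxazolidin-2-one | O=C(C[C@H](O[Si](CC)(CC)CC)C=C)N1[C@@H](Cc2ccccc2)COC1=O | intermediate
17 | 2-[(4-methoxybenzyl)oxy]acetaldehyde | O=CCOCc1ccc(OC)cc1 | starting material
18 | dibutylboron (Z)-enolate of 16 | C=C[C@@H](O[Si](CC)(CC)CC)/C=C(\OB(CCCC)CCCC)N1[C@@H](Cc2ccccc2)COC1=O | intermediate
19 | (S)-4-benzyl-3-[(2R,3R)-2-{(S)-1-hydroxy-2-[(4-methoxybenzyl)oxy]ethyl}-3-(triethylsilyloxy)pent-4-enoyl]oxazolidin-2-one | O=C([C@@H]([C@H](O[Si](CC)(CC)CC)C=C)[C@H](O)COCc1ccc(OC)cc1)N1[C@@H](Cc2ccccc2)COC1=O | intermediate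
20 | (2S,3R,4R)-3-(hydroxymethyl)-1-[(4-methoxybenzyl)oxy]-4-(triethylsilyloxy)hex-5-en-2-ol | C=C[C@@H](O[Si](CC)(CC)CC)[C@H](CO)[C@H](O)COCc1ccc(OC)cc1 | intermediate
21 | (2R,3R)-2-[(4S)-2-(4-methoxyphenyl)-1,3-dioxolan-4-yl]-3-(triethylsilyloxy)pent-4-en-1-ol (both acetal epimers) | C=C[C@@H](O[Si](CC)(CC)CC)[C@H](CO)[C@H]1COC(c2ccc(OC)cc2)O1 | intermediate
22 | (2R,3R)-2-[(4S)-2-(4-methoxyphenyl)-1,3-dioxolan-4-yl]-3-(triethylsilyloxy)pent-4-enal | C=C[C@@H](O[Si](CC)(CC)CC)[C@H](C=O)[C@H]1COC(c2ccc(OC)cc2)O1 | intermediate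
23 | {[(3R,4R)-6,6-dibromo-4-[(4S)-2-(4-methoxyphenyl)-1,3-dioxolan-4-yl]hexa-1,5-dien-3-yl]oxy}triethylsilane | C=C[C@@H](O[Si](CC)(CC)CC)[C@H](C=C(Br)Br)[C@H]1COC(c2ccc(OC)cc2)O1 | intermediate
24 | (2S,3R,4R)-3-(2,2-dibromovinyl)-2-[(4-methoxybenzyl)oxy]-4-(triethylsilyloxy)hex-5-en-1-ol | C=C[C@@H](O[Si](CC)(CC)CC)[C@H](C=C(Br)Br)[C@H](OCc1ccc(OC)cc1)CO | intermediate
25 | (2S,3R,4R)-3-(2,2-dibromovinyl)-2-[(4-methoxybenzyl)oxy]-4-(triethylsilyloxy)hex-5-enal | C=C[C@@H](O[Si](CC)(CC)CC)[C@H](C=C(Br)Br)[C@H](OCc1ccc(OC)cc1)C=O | intermediate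
26 | alkenyllithium from 7, {(E)-1-[(tert-butyldiphenylsilyl)oxy]-6-methylhepta-2,6-dien-2-yl}lithium | C=C(C)CC/C=C(\[Li])CO[Si](c1ccccc1)(c1ccccc1)C(C)(C)C | intermediate
27 | alkenylmagnesium bromide from 7 | C=C(C)CC/C=C(\[Mg]Br)CO[Si](c1ccccc1)(c1ccccc1)C(C)(C)C | intermediate
28 | (3R,4R,5S,6S,7Z)-7-{[(tert-butyldiphenylsilyl)oxy]methyl}-4-(2,2-dibromovinyl)-5-[(4-methoxybenzyl)oxy]-11-methyl-3-(triethylsilyloxy)dodeca-1,7,11-trien-6-ol | C=C[C@@H](O[Si](CC)(CC)CC)[C@H](C=C(Br)Br)[C@H](OCc1ccc(OC)cc1)[C@@H](O)/C(CO[Si](c1ccccc1)(c1ccccc1)C(C)(C)C)=C\CCC(C)=C | intermediate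
29 | (1S,2Z,6Z,8R,9R,10S)-2-{[(tert-butyldiphenylsilyl)oxy]methyl}-9-(2,2-dibromovinyl)-10-[(4-methoxybenzyl)oxy]-6-methyl-8-(triethylsilyloxy)cyclodeca-2,6-dien-1-ol | C/C1=C/[C@@H](O[Si](CC)(CC)CC)[C@H](C=C(Br)Br)[C@H](OCc2ccc(OC)cc2)[C@@H](O)/C(CO[Si](c2ccccc2)(c2ccccc2)C(C)(C)C)=C\CC1 | intermediate
30 | (1S,2Z,6Z,8R,9R,10S)-2-{[(tert-butyldiphenylsilyl)oxy]methyl}-9-ethynyl-10-[(4-methoxybenzyl)oxy]-6-methyl-8-(triethylsilyloxy)cyclodeca-2,6-dien-1-ol | C/C1=C/[C@@H](O[Si](CC)(CC)CC)[C@H](C#C)[C@H](OCc2ccc(OC)cc2)[C@@H](O)/C(CO[Si](c2ccccc2)(c2ccccc2)C(C)(C)C)=C\CC1 | intermediate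
31 | 2-methyl-2-(triethylsilyloxy)propanoic 2,4,6-trichlorobenzoic anhydride | CC[Si](CC)(CC)OC(C)(C)C(=O)OC(=O)c1c(Cl)cc(Cl)cc1Cl | intermediate
32 | (1S,2Z,6Z,8R,9R,10S)-2-{[(tert-butyldiphenylsilyl)oxy]methyl}-9-ethynyl-10-[(4-methoxybenzyl)oxy]-6-methyl-8-(triethylsilyloxy)cyclodeca-2,6-dien-1-yl 2-methyl-2-(triethylsilyloxy)propanoate | C/C1=C/[C@@H](O[Si](CC)(CC)CC)[C@H](C#C)[C@H](OCc2ccc(OC)cc2)[C@@H](OC(=O)C(C)(C)O[Si](CC)(CC)CC)/C(CO[Si](c2ccccc2)(c2ccccc2)C(C)(C)C)=C\CC1 | intermediate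
33 | (1S,2Z,6Z,8R,9R,10S)-2-{[(tert-butyldiphenylsilyl)oxy]methyl}-9-ethynyl-10-hydroxy-6-methyl-8-(triethylsilyloxy)cyclodeca-2,6-dien-1-yl 2-methyl-2-(triethylsilyloxy)propanoate | C/C1=C/[C@@H](O[Si](CC)(CC)CC)[C@H](C#C)[C@H](O)[C@@H](OC(=O)C(C)(C)O[Si](CC)(CC)CC)/C(CO[Si](c2ccccc2)(c2ccccc2)C(C)(C)C)=C\CC1 | intermediate
34 | (1S,2Z,6Z,8R,9R,10S)-2-{[(tert-butyldiphenylsilyl)oxy]methyl}-9-ethynyl-6-methyl-10-[(2-methylpropanoyl)oxy]-8-(triethylsilyloxy)cyclodeca-2,6-dien-1-yl 2-methyl-2-(triethylsilyloxy)propanoate | C/C1=C/[C@@H](O[Si](CC)(CC)CC)[C@H](C#C)[C@H](OC(=O)C(C)C)[C@@H](OC(=O)C(C)(C)O[Si](CC)(CC)CC)/C(CO[Si](c2ccccc2)(c2ccccc2)C(C)(C)C)=C\CC1 | intermediate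
35 | (1S,2Z,6Z,8R,9S,10S)-2-{[(tert-butyldiphenylsilyl)oxy]methyl}-9-ethynyl-8-hydroxy-6-methyl-10-[(2-methylpropanoyl)oxy]cyclodeca-2,6-dien-1-yl 2-hydroxy-2-methylpropanoate | C/C1=C/[C@@H](O)[C@H](C#C)[C@H](OC(=O)C(C)C)[C@@H](OC(=O)C(C)(C)O)/C(CO[Si](c2ccccc2)(c2ccccc2)C(C)(C)C)=C\CC1 | intermediate
36 | (3aS,4S,5S,6Z,10Z,11aR)-6-{[(tert-butyldiphenylsilyl)oxy]methyl}-10-methyl-3-methylidene-4-[(2-methylpropanoyl)oxy]-2-oxo-2,3,3a,4,5,8,9,11a-octahydrocyclodeca[b]furan-5-yl 2-hydroxy-2-methylpropanoate | C/C1=C/[C@H]2OC(=O)C(=C)[C@@H]2[C@H](OC(=O)C(C)C)[C@@H](OC(=O)C(C)(C)O)/C(CO[Si](c3ccccc3)(c3ccccc3)C(C)(C)C)=C\CC1 | intermediate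
37 | (3aS,4S,5S,6Z,10Z,11aR)-6-(hydroxymethyl)-10-methyl-3-methylidene-4-[(2-methylpropanoyl)oxy]-2-oxo-2,3,3a,4,5,8,9,11a-octahydrocyclodeca[b]furan-5-yl 2-hydroxy-2-methylpropanoate (CNP0220567.2) | C/C1=C/[C@H]2OC(=O)C(=C)[C@@H]2[C@H](OC(=O)C(C)C)[C@@H](OC(=O)C(C)(C)O)/C(CO)=C\CC1 | target

## Step count and risks

Total step count: 24 (steps 1–4 alkenyl iodide, step 5 acid, steps 6–24 main line).
Longest linear sequence: 19 steps (steps 6 to 24).

Steps most likely to fail:

1. Step 17 (ring-closing metathesis). Intermolecular metathesis at the C5 vinyl group (oligomerisation) may outrun closure onto the hindered 1,1-disubstituted alkene, and the ring alkene may form partly with E geometry. Fallback, relay ring-closing metathesis, setting out from 7 and 25 and returning at 29: selective ozonolysis of the 1,1-disubstituted alkene of 7 (O3, CH2Cl2/MeOH, −78 °C; PPh3) should give (Z)-7-[(tert-butyldiphenylsilyl)oxy]-6-iodohept-5-en-2-one F1. Wittig reaction of F1 with the ylide from (hex-5-en-1-yl)triphenylphosphonium bromide and KN(SiMe3)2 gives the relay iodide tert-butyl{[(2Z)-2-iodo-6-methyldodeca-2,6,11-trien-1-yl]oxy}diphenylsilane F2 (either geometry at the new alkene serves). Addition of F2 to 25 under the conditions of step 16 gives the relay tetraene F3. With the second-generation Grubbs catalyst the ruthenium carbene is loaded at the unhindered terminal alkene of F3, expels cyclopentene to place the alkylidene directly on C4, and this closes onto the C5 vinyl group to give 29.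

2. Step 16 (alkenylmagnesium addition). Non-chelated (Felkin-type) attack may compete with the magnesium chelate and erode the facial selectivity at C9; silyl migration or elimination in the β-silyloxy alkenyllithium may lower the conversion. Fallback, setting out from crude 28 (C9 epimer mixture) and returning at 28: Dess–Martin oxidation to the enone (3R,4R,5S,7Z)-7-{[(tert-butyldiphenylsilyl)oxy]methyl}-4-(2,2-dibromovinyl)-5-[(4-methoxybenzyl)oxy]-11-methyl-3-(triethylsilyloxy)dodeca-1,7,11-trien-6-one F4, then reagent-controlled Corey–Bakshi–Shibata reduction ((S)-2-methyl-CBS-oxazaborolidine, catecholborane, toluene, −78 °C). With the 2-substituted alkenyl group as the larger ketone substituent this reagent should deliver the (9S)-alcohol, and the Felkin preference of the α-alkoxy ketone points the same way.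

3. Step 23 (cyclocarbonylation). The catalyst may be diverted: reduction to zerovalent palladium would allow ionisation of the allylic C9 ester or of the allylic C6–O bond of the product, and alkyne insertion may be slow on the medium ring. Fallback, a radical route to the same C11–C12 bond, setting out from 35 and returning at 36: COCl2, pyridine, CH2Cl2, 0 °C, then PhSeH, pyridine converts the secondary O6–H (the hindered tertiary hydroxyl should not react) into the Se-phenyl selenocarbonate F5. Bu3SnH, AIBN, benzene, 80 °C (slow addition) generates the alkoxycarbonyl radical, which cyclises 5-exo-dig onto the ethynyl group; hydrogen transfer to the resulting vinyl radical gives 36.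

Further compounds
F1 | step 17 | (Z)-7-[(tert-butyldiphenylsilyl)oxy]-6-iodohept-5-en-2-one | CC(=O)CC/C=C(\I)CO[Si](c1ccccc1)(c1ccccc1)C(C)(C)C
F2 | step 17 | tert-butyl{[(2Z)-2-iodo-6-methyldodeca-2,6,11-trien-1-yl]oxy}diphenylsilane (6E/6Z mixture) | C=CCCCC=C(C)CC/C=C(\I)CO[Si](c1ccccc1)(c1ccccc1)C(C)(C)C
F3 | step 17 | relay analogue of 28 carrying a hex-5-enylidene group on C4 | C=C[C@@H](O[Si](CC)(CC)CC)[C@H](C=C(Br)Br)[C@H](OCc1ccc(OC)cc1)[C@@H](O)/C(CO[Si](c1ccccc1)(c1ccccc1)C(C)(C)C)=C\CCC(C)=CCCCC=C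
F4 | step 16 | (3R,4R,5S,7Z)-7-{[(tert-butyldiphenylsilyl)oxy]methyl}-4-(2,2-dibromovinyl)-5-[(4-methoxybenzyl)oxy]-11-methyl-3-(triethylsilyloxy)dodeca-1,7,11-trien-6-one | C=C[C@@H](O[Si](CC)(CC)CC)[C@H](C=C(Br)Br)[C@H](OCc1ccc(OC)cc1)C(=O)/C(CO[Si](c1ccccc1)(c1ccccc1)C(C)(C)C)=C\CCC(C)=C
F5 | step 23 | Se-phenyl selenocarbonate of 35 at O6 | C/C1=C/[C@@H](OC(=O)[Se]c2ccccc2)[C@H](C#C)[C@H](OC(=O)C(C)C)[C@@H](OC(=O)C(C)(C)O)/C(CO[Si](c2ccccc2)(c2ccccc2)C(C)(C)C)=C\CC1
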